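The earlier runs and the new flask come from a simulation on assumed constants, and the scatter is random.

A second in Tuesday's flask buys less L than a second in Monday's: 1.0% after 50.0 s against 5.1% after 25.0 s.

| flask | Z | Q | remark | time |
|---|---|---|---|---|
| Tuesday's | 1.1 M | 1.1 equiv | the very flask that is asked about, followed so far |  |
| Monday's | 2.2 M | 1.1 equiv | run made earlier |  |
| flask | 1.1 M | 1.10 equiv |  | 2.0 min |

| run | time / s | Z / % | L / % |
|---|---|---|---|
| Tuesday's | 10.0 | 99.4 | 0 |
| Tuesday's | 15.0 | 100.1 | 0 |
| Tuesday's | 25.0 | 98.6 | 0 |
| Tuesday's | 40.0 | 99.6 | 0 |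
| Tuesday's | 50.0 | 98.9 | 1.0 |
| Tuesday's | 60.0 | 98.6 | 1.8 |
| Monday's | 10.0 | 100.1 | 0.8 |
| Monday's | 15.0 | 99.3 | 0.8 |
| Monday's | 25.0 | 94.8 | 5.1 |
| Monday's | 40.0 | 59.5 | 42.0 |
| Monday's | 60.0 | 20.2 | 80.2 |
| Monday's | 80.0 | 8.7 | 91.0 |

(scatter of a reading: 0.5 percentage points)

- at 2.0 min, what has stopped the reaction, if anything has (all of Z has reacted / it is still moving / Q has run out first)
- how much of the Z has reacted by 2.0 min
- how much L there is at 2.0 min, in percent of the Z charged

- the numbers in the tables scatter with a standard deviation of 0.5 percentage points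
- the reaction counts as stopped when no species that holds the Z changes by six tenths of a point or more over the second half of the time

Those two times differ by the charge ratio, 2.00, so the zero of the scale, a two-body clock stretched by that ratio, fails. The useful measure is the clock of the rise, as in autocatalysis: the growth per second of the ratio of L to Z. Monday's readings at 25.0 s and 40.0 s give 0.172 s⁻¹.

Tuesday's 1.8% at 60.0 s lies between Monday's readings at 15.0 s and 25.0 s, so the stretch lies between 2.40 and 4.00. Carried from that reading to 2.0 min, the smaller stretch gives an estimated ceiling of 57.1% L.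

The larger stretch equals the square of the charge ratio, as expected if Z, Q and L all enter the rate. This reckoning commits to that square: Tuesday's clock, Monday's clock divided by the squared charge ratio, is 0.0429 s⁻¹. It gives an estimated floor of 19.3% L, with Z remaining.

The forecast lies inside the bracket: it is still moving, conversion 28%, L 28%. “That point lies on the steep part of the curve, so the estimate is uncertain.”

The flask gives: it is still moving, conversion 20.5%, L 20.5%.

    L → E (k = 3.30 × 10⁻⁶ s⁻¹)
    Z + Q + L → 2 L (k = 0.0400 L² mol⁻² s⁻¹)
    Z + Q → L (k = 2.40 × 10⁻⁵ L mol⁻¹ s⁻¹)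

In the asked flask, Z + Q → L turned over 0.324% of the Z charged by 2.0 min, and Z + Q + L → 2 L carried the remaining 20 percentage points. At that time 79.5% of the Z charged and 81.3% of Q's own charge stood in the flask. The square clock's figure lies 1.2 points below the flask, and the forecast 7.5 points above it.

A neighbour charged with 0.28 M of Z, at the same equivalents, is reckoned by the square at a clock of 0.00278 s⁻¹: 0.334 e-foldings in 2.0 min against 5.15 in the asked flask. Its L reaches 0.110%, with 99.9% of its Z still there.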